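## The problem

The target 22 is a linear pentamer: five benzene rings, lettered A (the 2,4,6-trihydroxyphenyl end) to E (the 3,4,5-trihydroxyphenyl end), joined only by four diaryl ether oxygens and carrying thirteen free hydroxyls. It has no stereocentre and no ring fusion, so nothing has to be controlled in space. What has to be controlled is position: each ring has its own oxygenation pattern (A 1,2,4,6; B 1,2,3,5; C 1,3,4,5; D 1,2,3,4,5; E 1,3,4,5), and seventeen oxygens of nearly equal character must each land on the right carbon. Every ether bridge joins a crowded carbon to an open one: A-C1, B-C2, C-C4 and D-C2 each lie between two oxygen-bearing carbons, while their partners B-C1, C-C1, D-C1 and E-C1 have at least one free neighbour. In a metal-mediated ether synthesis the crowded carbon is therefore best made the phenol and the open carbon the halide or boronic acid. The free polyphenol, above all the pyrogallol units of rings D and E, is oxidised easily in air once deprotonated, so all thirteen hydroxyls must travel as alkyl ethers and be released together at the end under acidic, oxygen-free conditions. The chromium carbene intermediates and the electron-rich phenols on the way are likewise sensitive to air and light. The feature that opens a ring-forming route is ring B: its oxygens at C2 and C5 are para (a hydroquinone pattern) with further oxygens at C1 and C3. Benzannulation of an alkenyl(methoxy)carbene pentacarbonylchromium complex delivers exactly this: C5 with its methoxy from the carbene carbon, C2 with a free hydroxyl from CO, C6–C1 from the vinyl group (which brings the ring A ether in on C1) and C4–C3 from an ynol ether.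

## Retrosynthesis

Rings and ring atoms are named as above; all numbers refer to the compound list.

**22 from 21.** The last operation can only be the release of the hydroxyls, so the first cut is of thirteen O–alkyl bonds. In 21 twelve oxygens are methyl ethers and the oxygen on B-C3 is an ethyl ether, the mark left by the alkyne of the key step. Simple alkyl ethers are preferred to benzyl or silyl groups because they survive organolithium, peracid and copper-mediated steps and add no bulk beside the crowded ether carbons. The forward step must cleave both kinds of alkyl ether completely and leave the four diaryl ether bonds alone.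

**21 from 12 and 20.** The B–O–C bridge is cut on the ring C side, between the oxygen on B-C2 and C-C1. This cut divides the molecule most evenly (two rings and three rings), and its crowded terminus B-C2 is exactly the hydroxyl that the benzannulation leaves free. Cutting the A–B bridge would waste that hydroxyl; cutting C–D or D–E would force a four-ring piece through the organometallic chemistry. The precursors are the dimer phenol 12 and the trimer bromide 20, whose bromine sits on C-C1 between two unsubstituted carbons. The forward reaction must join a phenol substituted at both ortho positions to an electron-rich but unhindered aryl bromide.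

**12 from 9 and 10.** Ring B is taken apart completely: the C4–C5, C2–C3 and C1–C2 bonds are cut, and C2 is returned to a carbonyl ligand of 9. A route to 12 by ether coupling on a ready-made 1,2,3,5-tetraoxygenated benzene would have to tell three ring B oxygens apart. Here each oxygen arrives on a different component: methoxy on the carbene carbon, ethoxy on the alkyne, the ring A ether on the vinyl carbon and the free hydroxyl from the carbonyl ligand. The precursors are acyclic: the three-carbon complex 9 and the two-carbon ynol ether 10. The forward reaction must insert the alkyne with the ethoxy-bearing carbon away from the carbene carbon and must insert CO before the ring closes.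

**9 from 7 and 3; 7 from 4 and 5; 3 from 1.** The bond between the ring A oxygen and the vinyl carbon is cut, which leads to the alkynyl carbene complex 7 as Michael acceptor and the phenol 3 as nucleophile. This puts the crowded A-C1 oxygen in the nucleophile and needs no metal-mediated coupling for the A–B bridge. Complex 7 is cut at the bond between carbene carbon and alkyne into the silyl-protected acetylene 4 and a carbonyl ligand of 5. The hydroxyl of 3 is traced to the formyl group of the aldehyde 1 by exchange of a C–C for a C–O bond. The forward addition must occur at oxygen of 3, lose the silyl group and give the E double bond.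

**20 from 18 and 19; 18 from 16; 16 from 14 and 15; 14 from 13.** The D–O–E bridge is cut on the ring E side, so the crowded D-C2 is the phenol (18) and the open E-C1 the boronic acid (19). A boronic acid is chosen over a halide here because the bromine on ring C must survive this coupling. The hydroxyl on D-C2 is traced to a formyl group (16), which earlier activates its ortho bromide. The C–O–D bridge is cut on the ring D side into the ortho-bromobenzaldehyde 14 and the phenol 15, so the crowded C-C4 is again the nucleophile. The formyl carbon of 14 is removed to leave the symmetrical bromide 13. The forward sequence needs a formylation that has only one possible site, and an ether coupling that distinguishes the activated bromide of 14 from the unactivated one of 15.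

## Roads not taken

**Alternative 1:** Both ether bonds of ring C are cut on the ring C side, and ring C becomes a 1,4-dielectrophile activated by a metal: the complex [CpRu(η6-2,5-dichloro-1,3-dimethoxybenzene)]PF6 A1. In the forward key step A1 would react under mild base first with the A–B phenol 2,4-dimethoxy-6-(2,4,6-trimethoxyphenoxy)phenol A2 at the open chloride and then with the D–E phenol 3,4,5-trimethoxy-2-(3,4,5-trimethoxyphenoxy)phenol A3 at the chloride between the two methoxy groups. The product is the ring C-bound complex A4 of the tridecamethyl ether, which is then decomplexed and demethylated. In convergence this road is better than the chosen one: two bridges form in one flask, and the carbon between two methoxy groups, a poor site for copper-mediated coupling as a halide, is made electrophilic by the metal. Its weak points are these: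
- Site selection between the two chlorides rests only on a steric difference, and the first nucleophile A2 is itself hindered.
- After the first substitution the arene is more electron-rich, and the remaining chloride is flanked on both sides when the ortho-substituted A3 must attack it.
- The ruthenium is stoichiometric.
- A2 and A3 still have to be made separately, so no ring construction is saved.

The chosen plan sets against this a ring B whose oxygen pattern is fixed by the order of bond formation and not by selection between two similar leaving groups, and ether couplings in which the crowded carbon is always the phenol. It concedes a longer endgame and an unproven key step.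

**Alternative 2:** Ring A is cut at its C2–C3 and C5–C6 bonds and built by a double Claisen condensation of dimethyl 2-(2-benzyloxy-3,5-dimethoxyphenoxy)malonate A5 with the dianion of dimethyl 3-oxoglutarate A6 under alkoxide base. This gives the isophthalate A7, dimethyl 5-(2-benzyloxy-3,5-dimethoxyphenoxy)-2,4,6-trihydroxyisophthalate. The key step is safer than a benzannulation: it is classical enolate chemistry without a metal, and both partners are symmetrical, so no regiochemical question arises. In this respect it is better than the chosen plan. For this target, however, it spends the ring-forming step on the easiest ring, since the ring A pattern is obtained in one step as 3 from 1. It also presupposes the hard part: A5 already contains ring B with its oxygens differentiated. After the condensation two ester groups must be hydrolysed and lost as CO2, three hydroxyls masked again and the benzyl group removed before the dimer can be coupled with 20. The chosen plan builds the ring that cannot be bought and obtains in 12 a dimer ready for coupling, at the price of a riskier key step.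

**Alternative 3:** Ring C is cut at its C2–C3 and C1–C6 bonds and formed by a Danheiser benzannulation. The cyclobutenone A8 (3-ethoxy-4-aryloxy, carrying the D–E dimer) would open thermally to a vinylketene and add to the ethynyl ether A9 of the A–B dimer. Ring opening and six-electron closure would then give the pentamer A10 with all four ring C oxygens in place. This is the most convergent of the four roads: two dimers are united without metal, the central ring is made at the same time, and no late ether coupling is needed; here it is better than the chosen plan. Its weak points lie in the partners. An aryl ethynyl ether of an electron-rich phenol substituted at both ortho positions (A9) and a 4-aryloxy-3-ethoxycyclobutenone (A8) are both hard to make and labile, each needs several steps from a dimer that must first be assembled, and the one risky step consumes two advanced fragments. The chosen plan also uses an ynol ether in a benzannulation that ends in a six-electron ring closure, but its partners 9 and 10 are two steps from purchased materials or bought, and a failure costs only a small early fragment. Against this it needs one further ether coupling (step 9).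

Key step: step 4

Assumption: BBr3 is taken to cleave the aryl ethyl ether on ring B together with the twelve methyl ethers, and 13, 15, 19 and a hexane solution of 10 are taken as purchasable.

## Route

Step 1
Reactants: 1 2,4,6-trimethoxybenzaldehyde
Product: 3 2,4,6-trimethoxyphenol, via 2,4,6-trimethoxyphenyl formate 2 (not isolated)
Conditions: mCPBA (1.2 equiv), CH2Cl2, 0 °C to rt; aq. NaHCO3 wash; then K2CO3 (cat.), MeOH, rt, argon
Reagents that add atoms: mCPBA (3-chloroperbenzoic acid), OOC(=O)c1cccc(Cl)c1
Why: Baeyer–Villiger oxidation of an electron-rich benzaldehyde: the trimethoxyphenyl group migrates in the Criegee adduct to give formate 2, and mild methanolysis frees the phenol, which is kept under argon because it is easily oxidised.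

Step 2
Reactants: 4 trimethylsilylacetylene; 5 Cr(CO)6
Product: 7 pentacarbonyl[1-methoxy-3-(trimethylsilyl)prop-2-yn-1-ylidene]chromium, via lithium acyl chromate 6 (not isolated)
Conditions: 4, n-BuLi, THF, −78 °C; add to 5, THF, 0 °C to rt; evaporate; Me3OBF4, CH2Cl2, 0 °C, argon
Reagents that add atoms: Me3OBF4 (trimethyloxonium tetrafluoroborate), C[O+](C)C.F[B-](F)(F)F
Why: Fischer carbene synthesis: the lithium acetylide adds to a carbonyl ligand of Cr(CO)6 to give acyl chromate 6, which the hard oxonium salt alkylates on oxygen; the silyl group caps the alkyne because the parent ethynyl complex cannot be stored.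

Step 3
Reactants: 7 pentacarbonyl[1-methoxy-3-(trimethylsilyl)prop-2-yn-1-ylidene]chromium; 3 2,4,6-trimethoxyphenol
Product: 9 pentacarbonyl[(E)-1-methoxy-3-(2,4,6-trimethoxyphenoxy)prop-2-en-1-ylidene]chromium, via pentacarbonyl(1-methoxyprop-2-yn-1-ylidene)chromium 8 (not isolated)
Conditions: 3 (2.2 equiv), NaH (10 mol %), THF, −30 °C to rt, argon, dark
Reagents that add atoms: none
Why: Oxa-Michael addition to an alkynyl Fischer carbene complex with desilylation in the same flask: the carbene carbon makes the alkyne as electrophilic as an ynone and the alkynyl–silicon bond labile, so the phenoxide should first take the silyl group (giving 8 and the silyl ether of 3) and then add to the terminal carbon. The ortho and para carbons of 3 carry methoxy groups, so only attack through oxygen is open, and the push–pull double bond should equilibrate to the E isomer.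

Step 4
Reactants: 9 pentacarbonyl[(E)-1-methoxy-3-(2,4,6-trimethoxyphenoxy)prop-2-en-1-ylidene]chromium; 10 ethoxyacetylene
Product: 12 2-ethoxy-4-methoxy-6-(2,4,6-trimethoxyphenoxy)phenol, via tricarbonylchromium arene complex of the phenol 11 (not isolated)
Conditions: 10 (3 equiv, hexane solution), degassed THF, 55 °C, sealed tube, argon; then Et2O, air, daylight, rt
Reagents that add atoms: none
Why: Proposed new method: the closest known reaction type is the Dötz benzannulation of alkenyl(alkoxy)carbene pentacarbonylchromium complexes with alkynes, and what is new is a 2-aryloxyvinyl group on the carbene carbon combined with an ynol ether as the alkyne. Thermal loss of one cis carbonyl ligand should let 10 coordinate and insert into the chromium–carbene bond, the carbene carbon joining the unsubstituted alkyne carbon (C5–C4). Insertion of CO at the new carbene carbon forms the C3–C2 bond and a chromium-bound dienylketene, whose ring closure onto the aryloxy-bearing vinyl carbon (C2–C1) gives a cyclohexadienone that enolises to the Cr(CO)3-bound phenol 11; air and daylight then release 12. Ring B is thus closed by a formal [3+2+1] assembly that ends in a thermal six-electron electrocyclisation, and no stereocentre is formed. The regiochemistry needed, ethoxy next to the new hydroxyl, is secured twice: the substituted alkyne carbon prefers the position next to chromium on steric grounds, and the nucleophilic unsubstituted carbon of the ynol ether is the one that attacks the electrophilic carbene carbon. The chemoselectivity needed is six- over five-membered ring formation; chromium, an ethereal solvent, moderate temperature and excess alkyne favour CO insertion, and an aryloxy group is a far weaker donor than the amino groups known to divert such complexes to five-membered rings. The E geometry of 9 turns the aryloxy group outward in the ring closure, so the ring A ether should not hinder it.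

Step 5
Reactants: 13 5-bromo-1,2,3-trimethoxybenzene
Product: 14 6-bromo-2,3,4-trimethoxybenzaldehyde
Conditions: Cl2CHOMe, TiCl4, CH2Cl2, −10 to 0 °C; then ice water
Reagents that add atoms: dichloromethyl methyl ether, COC(Cl)Cl; water, O
Why: Rieche formylation (electrophilic aromatic substitution): the two free positions of 13 are equivalent and each is ortho and para to a methoxy group, so a single aldehyde should result; the reaction is kept cold and short to avoid TiCl4-induced loss of the methyl group next to the new formyl group.

Step 6
Reactants: 14 6-bromo-2,3,4-trimethoxybenzaldehyde; 15 4-bromo-2,6-dimethoxyphenol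
Product: 16 6-(4-bromo-2,6-dimethoxyphenoxy)-2,3,4-trimethoxybenzaldehyde
Conditions: CuI (10 mol %), picolinic acid (20 mol %), K3PO4, DMSO, 80 °C, argon
Reagents that add atoms: none
Why: Ullmann diaryl ether synthesis in its most favourable form: the bromide of 14 is activated by the ortho formyl group and has one free neighbour, while the bromide of 15 sits para to a phenoxide oxygen and is deactivated toward CuI, so the hindered phenol should couple at the aldehyde ring without self-condensation.

Step 7
Reactants: 16 6-(4-bromo-2,6-dimethoxyphenoxy)-2,3,4-trimethoxybenzaldehyde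
Product: 18 6-(4-bromo-2,6-dimethoxyphenoxy)-2,3,4-trimethoxyphenol, via 6-(4-bromo-2,6-dimethoxyphenoxy)-2,3,4-trimethoxyphenyl formate 17 (not isolated)
Conditions: mCPBA (1.2 equiv), CH2Cl2, 0 °C to rt; aq. NaHCO3 wash; then K2CO3 (cat.), MeOH, rt, argon
Reagents that add atoms: mCPBA (3-chloroperbenzoic acid), OOC(=O)c1cccc(Cl)c1
Why: Baeyer–Villiger oxidation: an aryl group with two ortho oxygen substituents migrates readily, the formate 17 is cleaved by methanolysis to the phenol that will carry ring E, and the aryl bromide is inert to peracid.

Step 8
Reactants: 18 6-(4-bromo-2,6-dimethoxyphenoxy)-2,3,4-trimethoxyphenol; 19 3,4,5-trimethoxyphenylboronic acid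
Product: 20 5-bromo-1,3-dimethoxy-2-[3,4,5-trimethoxy-2-(3,4,5-trimethoxyphenoxy)phenoxy]benzene
Conditions: Cu(OAc)2 (1 equiv), pyridine, 4 Å molecular sieves, CH2Cl2, dry air, rt
Reagents that add atoms: none
Why: Chan–Lam coupling: an electron-rich boronic acid without ortho substituents is transferred at room temperature even to phenols substituted at both ortho positions, air returns the copper to the divalent state, and these oxidative conditions leave the ring C bromide untouched, which a second Ullmann reaction at this stage would not guarantee.

Step 9
Reactants: 12 2-ethoxy-4-methoxy-6-(2,4,6-trimethoxyphenoxy)phenol; 20 5-bromo-1,3-dimethoxy-2-[3,4,5-trimethoxy-2-(3,4,5-trimethoxyphenoxy)phenoxy]benzene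
Product: 21 5-[2-ethoxy-4-methoxy-6-(2,4,6-trimethoxyphenoxy)phenoxy]-1,3-dimethoxy-2-[3,4,5-trimethoxy-2-(3,4,5-trimethoxyphenoxy)phenoxy]benzene
Conditions: CuI (20 mol %), picolinic acid (40 mol %), K3PO4, DMSO, 110 °C, argon
Reagents that add atoms: none
Why: Ligand-accelerated Ullmann diaryl ether synthesis: the crowded partner is the phenol 12 and the bromide of 20 has two free ortho positions, the arrangement in which CuI with picolinic acid couples 2,6-disubstituted phenols with electron-rich aryl bromides.

Step 10
Reactants: 21 5-[2-ethoxy-4-methoxy-6-(2,4,6-trimethoxyphenoxy)phenoxy]-1,3-dimethoxy-2-[3,4,5-trimethoxy-2-(3,4,5-trimethoxyphenoxy)phenoxy]benzene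
Product: 22 5-[2,4-dihydroxy-6-(2,4,6-trihydroxyphenoxy)phenoxy]-2-[3,4,5-trihydroxy-2-(3,4,5-trihydroxyphenoxy)phenoxy]benzene-1,3-diol
Conditions: BBr3 (excess), CH2Cl2, −78 °C to rt, argon; then H2O, 0 °C; reversed-phase isolation under argon
Reagents that add atoms: none
Why: Lewis acid dealkylation of aryl alkyl ethers: bromide attacks the alkyl carbon of each boron-coordinated ether, so the twelve methyl ethers and the ethyl ether should be cleaved while the four diaryl ethers, which offer no alkyl carbon, survive; acidic, oxygen-free work-up protects the polyphenol.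

## Compound list

1 | 2,4,6-trimethoxybenzaldehyde | COc1cc(OC)c(C=O)c(OC)c1 | starting material
2 | 2,4,6-trimethoxyphenyl formate | COc1cc(OC)c(OC=O)c(OC)c1 | intermediate (not isolated)
3 | 2,4,6-trimethoxyphenol | COc1cc(OC)c(O)c(OC)c1 | intermediate
4 | trimethylsilylacetylene | C#C[Si](C)(C)C | starting material
5 | Cr(CO)6 (chromium hexacarbonyl) | O=C=[Cr](=C=O)(=C=O)(=C=O)(=C=O)=C=O | starting material
6 | lithium pentacarbonyl[1-oxido-3-(trimethylsilyl)prop-2-yn-1-ylidene]chromate (lithium acyl chromate) | [Li+].[O-]C(C#C[Si](C)(C)C)=[Cr](=C=O)(=C=O)(=C=O)(=C=O)=C=O | intermediate (not isolated)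
7 | pentacarbonyl[1-methoxy-3-(trimethylsilyl)prop-2-yn-1-ylidene]chromium | COC(C#C[Si](C)(C)C)=[Cr](=C=O)(=C=O)(=C=O)(=C=O)=C=O | intermediate
8 | pentacarbonyl(1-methoxyprop-2-yn-1-ylidene)chromium | COC(C#C)=[Cr](=C=O)(=C=O)(=C=O)(=C=O)=C=O | intermediate (not isolated)
9 | pentacarbonyl[(E)-1-methoxy-3-(2,4,6-trimethoxyphenoxy)prop-2-en-1-ylidene]chromium | COC(/C=C/Oc1c(OC)cc(OC)cc1OC)=[Cr](=C=O)(=C=O)(=C=O)(=C=O)=C=O | intermediate
10 | ethoxyacetylene | CCOC#C | starting material
11 | tricarbonyl[η6-2-ethoxy-4-methoxy-6-(2,4,6-trimethoxyphenoxy)phenol]chromium (hapticity not shown) | Oc1c(OCC)cc(OC)cc1Oc1c(OC)cc(OC)cc1OC.O=C=[Cr](=C=O)=C=O | intermediate (not isolated)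
12 | 2-ethoxy-4-methoxy-6-(2,4,6-trimethoxyphenoxy)phenol | Oc1c(OCC)cc(OC)cc1Oc1c(OC)cc(OC)cc1OC | intermediate
13 | 5-bromo-1,2,3-trimethoxybenzene | COc1cc(Br)cc(OC)c1OC | starting material
14 | 6-bromo-2,3,4-trimethoxybenzaldehyde | COc1cc(Br)c(C=O)c(OC)c1OC | intermediate
15 | 4-bromo-2,6-dimethoxyphenol | COc1cc(Br)cc(OC)c1O | starting material
16 | 6-(4-bromo-2,6-dimethoxyphenoxy)-2,3,4-trimethoxybenzaldehyde | COc1cc(Oc2c(OC)cc(Br)cc2OC)c(C=O)c(OC)c1OC | intermediate
17 | 6-(4-bromo-2,6-dimethoxyphenoxy)-2,3,4-trimethoxyphenyl formate | COc1cc(Oc2c(OC)cc(Br)cc2OC)c(OC=O)c(OC)c1OC | intermediate (not isolated)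
18 | 6-(4-bromo-2,6-dimethoxyphenoxy)-2,3,4-trimethoxyphenol | COc1cc(Oc2c(OC)cc(Br)cc2OC)c(O)c(OC)c1OC | intermediate
19 | 3,4,5-trimethoxyphenylboronic acid | COc1cc(B(O)O)cc(OC)c1OC | starting material
20 | 5-bromo-1,3-dimethoxy-2-[3,4,5-trimethoxy-2-(3,4,5-trimethoxyphenoxy)phenoxy]benzene | COc1cc(Br)cc(OC)c1Oc1cc(OC)c(OC)c(OC)c1Oc1cc(OC)c(OC)c(OC)c1 | intermediate
21 | 5-[2-ethoxy-4-methoxy-6-(2,4,6-trimethoxyphenoxy)phenoxy]-1,3-dimethoxy-2-[3,4,5-trimethoxy-2-(3,4,5-trimethoxyphenoxy)phenoxy]benzene | CCOc1cc(OC)cc(Oc2c(OC)cc(OC)cc2OC)c1Oc1cc(OC)c(Oc2cc(OC)c(OC)c(OC)c2Oc2cc(OC)c(OC)c(OC)c2)c(OC)c1 | intermediate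
22 | 5-[2,4-dihydroxy-6-(2,4,6-trihydroxyphenoxy)phenoxy]-2-[3,4,5-trihydroxy-2-(3,4,5-trihydroxyphenoxy)phenoxy]benzene-1,3-diol (CNP0243665.0) | Oc1cc(O)c(Oc2cc(O)cc(O)c2Oc2cc(O)c(Oc3cc(O)c(O)c(O)c3Oc3cc(O)c(O)c(O)c3)c(O)c2)c(O)c1 | target

## Step count and least certain steps

Total: 10 steps. Longest linear sequence: 6 steps (13 → 14 → 16 → 18 → 20 → 21 → 22). The chromium branch joins at step 9 after three steps from 1 or 4.

**Step 4 (key step).** CO insertion may be outrun by direct cyclisation of the vinylcarbene intermediate to five-membered rings, and the ynol ether may insert more than once or oligomerise. The donor-stabilised complex 9 may also need a temperature at which 10 is lost or decomposes. The fallback gives up the benzannulation and builds the dimer by ether coupling, with known chemistry throughout: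
- It sets out from 3, which is coupled with purchased 2-bromo-4,6-dimethoxybenzaldehyde under the conditions of step 6 to give 2,4-dimethoxy-6-(2,4,6-trimethoxyphenoxy)benzaldehyde F1.
- Baeyer–Villiger oxidation as in step 7 gives, through 2,4-dimethoxy-6-(2,4,6-trimethoxyphenoxy)phenyl formate F2, the phenol 2,4-dimethoxy-6-(2,4,6-trimethoxyphenoxy)phenol F3. F3 is the methyl analogue of 12 and the same compound as A2 above.
- Coupling of F3 with 20 as in step 9 gives the tridecamethyl ether 5-[2,4-dimethoxy-6-(2,4,6-trimethoxyphenoxy)phenoxy]-1,3-dimethoxy-2-[3,4,5-trimethoxy-2-(3,4,5-trimethoxyphenoxy)phenoxy]benzene F4.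
- BBr3 as in step 10 brings it back to the route at 22.

**Step 3.** Desilylation may lag behind addition, so that a silylated adduct forms or the free ethynyl complex 8 oligomerises. The phenoxide may also attack the carbene carbon and exchange the methoxy group. The fallback makes the carbene complex from an acid chloride (Semmelhack–Hegedus route):
- It sets out from 3, which adds to methyl propiolate (DABCO cat., CH2Cl2) to give methyl (E)-3-(2,4,6-trimethoxyphenoxy)prop-2-enoate F5.
- LiOH in aqueous THF gives (E)-3-(2,4,6-trimethoxyphenoxy)prop-2-enoic acid F6.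
- Oxalyl chloride gives (E)-3-(2,4,6-trimethoxyphenoxy)prop-2-enoyl chloride F7.
- K2Cr(CO)5, made from 5 and C8K, acylates at −78 °C to potassium pentacarbonyl[(E)-1-oxido-3-(2,4,6-trimethoxyphenoxy)prop-2-en-1-ylidene]chromate F8.
- Alkylation in the same flask with Me3OBF4 comes back to the route at 9.

**Step 6.** Chemoselectivity between the two aryl bromides may be lost: once 16 has formed, its ring C bromide can be attacked by remaining phenoxide and give oligomeric ethers. The fallback carries ring C without halogen and introduces the bromine last:
- It sets out from 14, which is coupled as in step 6 with 2,6-dimethoxyphenol to give 6-(2,6-dimethoxyphenoxy)-2,3,4-trimethoxybenzaldehyde F9.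
- Baeyer–Villiger oxidation gives, through 6-(2,6-dimethoxyphenoxy)-2,3,4-trimethoxyphenyl formate F10, the phenol 6-(2,6-dimethoxyphenoxy)-2,3,4-trimethoxyphenol F11.
- CuI/picolinic acid coupling with 5-iodo-1,2,3-trimethoxybenzene gives 1,3-dimethoxy-2-[3,4,5-trimethoxy-2-(3,4,5-trimethoxyphenoxy)phenoxy]benzene F12.
- Sterically controlled C–H borylation ([Ir(cod)OMe]2, 4,4'-di-tert-butyl-2,2'-bipyridine, B2pin2) should occur only at C1 of ring C, the one C–H with two unsubstituted neighbours. It gives 2-[3,5-dimethoxy-4-[3,4,5-trimethoxy-2-(3,4,5-trimethoxyphenoxy)phenoxy]phenyl]-4,4,5,5-tetramethyl-1,3,2-dioxaborolane F13.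
- CuBr2 in aqueous methanol replaces boron by bromine and comes back to the route at 20.

**Step 9.** The coupling of two electron-rich partners may be slow, with reductive loss of bromine from 20 and oxidative degradation of the phenoxide of 12 at 110 °C competing. The fallback changes the coupling from a reductive to an oxidative one at room temperature. It sets out from 20, which is converted by bromine–lithium exchange (n-BuLi, −78 °C), B(OiPr)3 and acidic work-up into [3,5-dimethoxy-4-[3,4,5-trimethoxy-2-(3,4,5-trimethoxyphenoxy)phenoxy]phenyl]boronic acid F14. Chan–Lam coupling of F14 with 12 under the conditions of step 8 comes back to the route at 21.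

**Step 10.** Cleavage may stop short, since the ethyl ether and the methyl ethers between two substituents react slowest, and the free tridecaphenol may be lost to oxidation during isolation. The fallback isolates the product in protected form. It sets out from 21: after BBr3 treatment the crude polyphenol is acetylated in the same flask (Ac2O, pyridine) to the tridecaacetate of 22 F15, which is stable and can be purified on silica, with partly alkylated material separated and resubmitted. Transesterification (K2CO3 cat., MeOH, argon, then acidification) comes back to the route at 22.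

## Further compounds

F1 | step 4 | 2,4-dimethoxy-6-(2,4,6-trimethoxyphenoxy)benzaldehyde | COc1cc(OC)c(C=O)c(Oc2c(OC)cc(OC)cc2OC)c1
F2 | step 4 | 2,4-dimethoxy-6-(2,4,6-trimethoxyphenoxy)phenyl formate | COc1cc(OC)c(OC=O)c(Oc2c(OC)cc(OC)cc2OC)c1
F3 | step 4 | 2,4-dimethoxy-6-(2,4,6-trimethoxyphenoxy)phenol | COc1cc(OC)c(O)c(Oc2c(OC)cc(OC)cc2OC)c1
F4 | step 4 | 5-[2,4-dimethoxy-6-(2,4,6-trimethoxyphenoxy)phenoxy]-1,3-dimethoxy-2-[3,4,5-trimethoxy-2-(3,4,5-trimethoxyphenoxy)phenoxy]benzene | COc1cc(OC)cc(Oc2c(OC)cc(OC)cc2OC)c1Oc1cc(OC)c(Oc2cc(OC)c(OC)c(OC)c2Oc2cc(OC)c(OC)c(OC)c2)c(OC)c1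
F5 | step 3 | methyl (E)-3-(2,4,6-trimethoxyphenoxy)prop-2-enoate | COC(=O)/C=C/Oc1c(OC)cc(OC)cc1OC
F6 | step 3 | (E)-3-(2,4,6-trimethoxyphenoxy)prop-2-enoic acid | OC(=O)/C=C/Oc1c(OC)cc(OC)cc1OC
F7 | step 3 | (E)-3-(2,4,6-trimethoxyphenoxy)prop-2-enoyl chloride | ClC(=O)/C=C/Oc1c(OC)cc(OC)cc1OC
F8 | step 3 | potassium pentacarbonyl[(E)-1-oxido-3-(2,4,6-trimethoxyphenoxy)prop-2-en-1-ylidene]chromate | [K+].[O-]C(/C=C/Oc1c(OC)cc(OC)cc1OC)=[Cr](=C=O)(=C=O)(=C=O)(=C=O)=C=O
F9 | step 6 | 6-(2,6-dimethoxyphenoxy)-2,3,4-trimethoxybenzaldehyde | COc1cc(Oc2c(OC)cccc2OC)c(C=O)c(OC)c1OC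
F10 | step 6 | 6-(2,6-dimethoxyphenoxy)-2,3,4-trimethoxyphenyl formate | COc1cc(Oc2c(OC)cccc2OC)c(OC=O)c(OC)c1OC
F11 | step 6 | 6-(2,6-dimethoxyphenoxy)-2,3,4-trimethoxyphenol | COc1cc(Oc2c(OC)cccc2OC)c(O)c(OC)c1OC
F12 | step 6 | 1,3-dimethoxy-2-[3,4,5-trimethoxy-2-(3,4,5-trimethoxyphenoxy)phenoxy]benzene | COc1cccc(OC)c1Oc1cc(OC)c(OC)c(OC)c1Oc1cc(OC)c(OC)c(OC)c1
F13 | step 6 | 2-[3,5-dimethoxy-4-[3,4,5-trimethoxy-2-(3,4,5-trimethoxyphenoxy)phenoxy]phenyl]-4,4,5,5-tetramethyl-1,3,2-dioxaborolane | COc1cc(B2OC(C)(C)C(C)(C)O2)cc(OC)c1Oc1cc(OC)c(OC)c(OC)c1Oc1cc(OC)c(OC)c(OC)c1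
F14 | step 9 | [3,5-dimethoxy-4-[3,4,5-trimethoxy-2-(3,4,5-trimethoxyphenoxy)phenoxy]phenyl]boronic acid | COc1cc(B(O)O)cc(OC)c1Oc1cc(OC)c(OC)c(OC)c1Oc1cc(OC)c(OC)c(OC)c1
F15 | step 10 | tridecaacetate of 22 | CC(=O)Oc1cc(OC(C)=O)c(Oc2cc(OC(C)=O)cc(OC(C)=O)c2Oc2cc(OC(C)=O)c(Oc3cc(OC(C)=O)c(OC(C)=O)c(OC(C)=O)c3Oc3cc(OC(C)=O)c(OC(C)=O)c(OC(C)=O)c3)c(OC(C)=O)c2)c(OC(C)=O)c1
A1 | alternative 1 | (η5-cyclopentadienyl)(η6-2,5-dichloro-1,3-dimethoxybenzene)ruthenium hexafluorophosphate (hapticity not shown) | COc1cc(Cl)cc(OC)c1Cl.[Ru+2].c1cc[cH-]c1.F[P-](F)(F)(F)(F)F
A2 | alternative 1 | 2,4-dimethoxy-6-(2,4,6-trimethoxyphenoxy)phenol | COc1cc(OC)c(O)c(Oc2c(OC)cc(OC)cc2OC)c1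
A3 | alternative 1 | 3,4,5-trimethoxy-2-(3,4,5-trimethoxyphenoxy)phenol | Oc1cc(OC)c(OC)c(OC)c1Oc1cc(OC)c(OC)c(OC)c1
A4 | alternative 1 | CpRu hexafluorophosphate complex of the tridecamethyl ether of 22, bound at ring C (hapticity not shown) | COc1cc(OC)c(Oc2cc(OC)cc(OC)c2Oc2cc(OC)c(Oc3cc(OC)c(OC)c(OC)c3Oc3cc(OC)c(OC)c(OC)c3)c(OC)c2)c(OC)c1.[Ru+2].c1cc[cH-]c1.F[P-](F)(F)(F)(F)F
A5 | alternative 2 | dimethyl 2-(2-benzyloxy-3,5-dimethoxyphenoxy)malonate | COC(=O)C(Oc1cc(OC)cc(OC)c1OCc1ccccc1)C(=O)OC
A6 | alternative 2 | dimethyl 3-oxoglutarate | COC(=O)CC(=O)CC(=O)OC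
A7 | alternative 2 | dimethyl 5-(2-benzyloxy-3,5-dimethoxyphenoxy)-2,4,6-trihydroxyisophthalate | COC(=O)c1c(O)c(C(=O)OC)c(O)c(Oc2cc(OC)cc(OC)c2OCc2ccccc2)c1O
A8 | alternative 3 | 3-ethoxy-4-[3,4,5-trimethoxy-2-(3,4,5-trimethoxyphenoxy)phenoxy]cyclobut-2-en-1-one | CCOC1=CC(=O)C1Oc1cc(OC)c(OC)c(OC)c1Oc1cc(OC)c(OC)c(OC)c1
A9 | alternative 3 | 2-(ethynyloxy)-1,5-dimethoxy-3-(2,4,6-trimethoxyphenoxy)benzene | C#COc1c(OC)cc(OC)cc1Oc1c(OC)cc(OC)cc1OC
A10 | alternative 3 | 3-ethoxy-5-[2,4-dimethoxy-6-(2,4,6-trimethoxyphenoxy)phenoxy]-2-[3,4,5-trimethoxy-2-(3,4,5-trimethoxyphenoxy)phenoxy]phenol | Oc1cc(Oc2c(OC)cc(OC)cc2Oc2c(OC)cc(OC)cc2OC)cc(OCC)c1Oc1cc(OC)c(OC)c(OC)c1Oc1cc(OC)c(OC)c(OC)c1
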